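**Early times.** At the start the flask held no dissolved gas. Gas crosses from the held gas phase and joins starting material over free catalyst, reversibly, to give product, while added ligand and pairing with itself remove free catalyst.

starting material 0.14 M; gas phase 28 mM (held); free catalyst 1.4 mM; added ligand 1.9 mM; time 8.0 min

- amount of product at 8.0 min, in percent of the starting material charged
- concentration of dissolved gas in solution at 4.0 min, in percent of saturation
- the change that raises the amount of product at 8.0 min, in percent of the starting material charged most ("none" if none brings more than 2 percentage points) (south-east / north / north-west / none)
- amount of product at 8.0 min, in percent of the starting material charged, after north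

- south-east: doubling the transfer coefficient of step 2, all else as stated
- north: doubling the saturation concentration of gas phase, all else as stated
- north-west: doubling the amount of free catalyst, all else as stated

- two of one species on the left: rate k times its square, two consumed each time
- at the start none of the gas is dissolved
- run time (flask): 8.0 min

    starting material + dissolved gas + free catalyst ⇌ free catalyst + product (K1 = 12.2 M⁻¹, k1 = 19100 M⁻² s⁻¹)
    gas phase ⇌ dissolved gas, rate k2*(csat - [dissolved gas]) (k2 = 0.0176 s⁻¹, csat = 28 mM)
    free catalyst + added ligand ⇌ idle complex (K3 = 6300 M⁻¹, k3 = 4.85 M⁻¹ s⁻¹)
    2 free catalyst → spent catalyst (k4 = 2.72 M⁻¹ s⁻¹)

**Two extremes.** I counted turnovers against a ceiling. In the rich extreme the catalyst never tires, so the reaction stands at equilibrium. The catalyst cancels from that balance, and the ratio of product to starting material equals K1 times the dissolved gas. This gives the equilibrium ceiling (thermodynamic control), the share of starting material in product when balanced against a saturated solution: 25.5%. Reaching it takes 25.5 turnovers per catalyst charged.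

In the poor extreme each free catalyst lasts one ligand half-life, 75.2 s, with dissolved gas stuck at 2.80 mM. Even so, it makes 563 forward turnovers, far more than needed, so I placed the real flask beside the rich extreme, following its gas.

**Gas clock.** Gas entering the solution is also banked as product. Taking a middle value for this storage, the solution fills 2.27 times slower than the transfer coefficient says. So I expected 84.4% of saturation at 4.0 min. For 8.0 min I expected dissolved gas at 27.3 mM, which gives 25.0% product.

The ceiling contains neither transfer coefficient nor catalyst, so south-east and north-west leave it at its value, while doubling saturation lifts it to 40.6%. That gain is more than 2 percentage points, so my choice was north.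

**The forecast.** The forecast gave 25%, 85%, north and 40.2%, reasoning that “the reaction tracks its equilibrium with the dissolved gas while the gas relaxes towards saturation”. Its value for north stood slightly below my ceiling.

**The result.** The simulation gave 25.1%, 85.0%, north and 40.4%. The gains were 15 points for north, 0.36 points for south-east and 0.0092 points for north-west.

**Earlier reading.** This flask's 25.1% was 98.4% of the ceiling 25.5%. The neighbour, the same flask read at 2.0 min, held 0.0165 M of dissolved gas. Putting that reading in place of saturation in the ceiling gives 16.7%, and the neighbour held 16.6% product, with 83% of its starting material left.

All constants are those of an exercise; the rest is arithmetic.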